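The data were generated by integration with made-up constants; scatter was added.

Amounts first: I counted what the charges could consume before I looked at any rates.

in all of them: activator 1.08 M
- birch: starting material 0.89 M; protic impurity 0.27 M; run made earlier
- elm: starting material 1.4 M; protic impurity 0.27 M; run made earlier
- oak: starting material 1.9 M; protic impurity 0.27 M; run made earlier
- summer: starting material 0.90 M; protic impurity 0.270 M; time 5.0 h
- midnight: starting material 2.5 M; protic impurity 0.270 M; time 2.5 h

- birch (time / h: ring / %, starting material / %): 0.333: 19.1, 16.5; 0.833: 32.4, 2.6; 1.50: 26.5, 0; 2.50: 20.5, 0
- elm (time / h: ring / %, starting material / %): 0.667: 22.1, 7.7; 1.33: 21.2, 0.7; 2.00: 20.2, 0; 2.50: 15.6, 0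
- oak (time / h: ring / %, starting material / %): 0.667: 15.1, 12.4; 1.33: 12.7, 5.0; 2.00: 12.7, 4.1; 2.50: 10.9, 3.9

(readings scatter by 1 percentage point)

- in percentages every species weighs as the starting material in it: one open dimer or self-condensation product counts as two
- the earlier runs were read with a standard deviation of 1 percentage point
- steps that have been proposed: starting material + activator -> activated form; activated form -> ring; starting material + activated form -> open dimer; 2 starting material -> self-condensation product; ring <-> isomer of the product; starting material + protic impurity -> quenched substrate

- which of the two ends with the higher amount of ring, in percent of the starting material charged ("neither" if they lie within 2 percentage points) (summer / midnight / neither)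
- ring at the end, in percent of the starting material charged, summer
- ring at the end, in percent of the starting material charged, midnight

1. Each activator can take two of starting material, one into the activated form and one into the open dimer, and each protic impurity takes one. Leaving self-condensation aside, that made 2.43 M, the capacity: the starting material that activator and impurity can consume between them.

2. Summer, at 0.90 M, lay below capacity. Midnight, at 2.5 M, lay above it by 0.0700 M, so I expected starting material to remain there.

3. My first estimate for midnight took ring per litre as flat: 0.218 M in elm and 0.207 M in oak at the last readings, which gave 8.28%.

4. The objection was the count. Once activator and impurity have gone, ring plus isomer equals capacity minus charge plus starting material left. With the starting material left held, that quantity shrinks as the charge rises, so a flat ring at midnight was doubtful.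

5. I took oak as used up, though its activator was never read. That gave ring plus isomer of 0.604 M, a share 0.559 of its activator, with ring 0.343 of that. If the activated form divides according to the mean starting material, these readings put open dimer over ring plus isomer, per molar of that mean, at 0.798 /M.

6. I then iterated for midnight. Oak's amount put in gave 0.674 M left and so 0.476 M of ring plus isomer. Going round again gave 0.546 M left and 0.487 M. Ring at midnight came to 6.68%.

7. For summer I continued birch's fall between its last two readings, which gave 10.8%. The objection was that the proposed reverse step from the isomer slows such a fall, so I took this as a low estimate. I committed to summer as the higher, with 10.8% or somewhat more against 6.68% for midnight.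

8. The forecast gave summer, with 12% and 8%, its midnight figure above mine: “Summer probably ends higher, though the margin is modest.”

9. The flask gave summer, with 15.3% for summer and 6.10% for midnight.

    starting material + activator → activated form (k = 0.0750 /M/min)
    activated form → ring (k = 0.0630 /min)
    starting material + activated form → open dimer (k = 0.130 /M/min)
    2 starting material → self-condensation product (k = 1.40 × 10⁻⁴ /M/min)
    ring ⇌ isomer of the product (K = 2.10, k = 0.00920 /min)
    starting material + protic impurity → quenched substrate (k = 0.0850 /M/min)

In summer, at charged amounts, the activated form's half-life by the open-dimer step was 0.099 h against 0.18 h by the ring step, and at 0.104 h its use by ring over dimer stood at 1.0. At midnight, with 0.179% of the activator left, capacity minus charge plus starting material left came to 0.328 M, and ring plus isomer stood at 0.341 M. A neighbour of summer, charged with 2.2 M of starting material, came after 5.00 h to 0.409 M by that count, stood at 0.417 M, and ended with 6.56% ring.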